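**Easy step.** You want a quick number, and you suspect the isomer of the product overtakes the target. I start with what is easy to read: how fast the isomer gains in the midnight run, which is this same flask followed so far.

common to all: starting material 0.80 M

| flask | reagent | protic impurity | remark | time |
|---|---|---|---|---|
| midnight | 1 equiv | 0.80 M | the very flask that is asked about, followed so far |  |
| flask | 1.00 equiv | 0.800 M |  | 50 h |

midnight run (percent of the starting material charged)

| time / h | target / % | isomer of the product / % |
|---|---|---|
| 1.33 | 2.7 | 0.4 |
| 4.00 | 8.8 | 2.1 |
| 8.00 | 12.9 | 7.2 |
| 10.0 | 13.5 | 9.4 |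
| 15.0 | 13.4 | 13.9 |
| 20.0 | 13.1 | 16.5 |

(scatter of a reading: 0.3 percentage points)

- ratio of target to isomer of the product at 1.5 h
- ratio of target to isomer of the product at 50 h
- which of target and isomer of the product there is more of at 50 h



**First pass.** Suppose the target turns into the isomer by a one-way step. The isomer's gain per hour should then follow the target. But the target reads 12.9% at 8.00 h and 13.1% at 20.0 h, while the gain from 15.0 h to 20.0 h is smaller by a factor of 2.12 than the gain from 8.00 h to 10.0 h. So I try a way back.

**Second pass.** The gain now goes with the target minus a fixed multiple of the isomer. The two intervals put that multiple at 0.622. I call it the standing ratio: the ratio of target to isomer at which the isomer stops gaining. It is a rough reading, given the scatter.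

**Going round.** Putting it back gives a forward constant of 0.137 h⁻¹. Early on, if the target grows steadily, the ratio is about 2 over that constant times the time, so I say 9.73 at 1.5 h. My relaxation half-life is 3.12 h, far shorter than 50 h, so I commit to 0.622 at 50 h, with the isomer ahead.

The forecast gives 8.5 and 0.48 with isomer of the product ahead, “a ratio near 0.5”.

**The flask.** It gives 11.0 and 0.715, with isomer of the product ahead, at 12.6% target and 17.6% isomer.

    starting material ⇌ intermediate A (K = 3.00, k = 0.110 h⁻¹)
    starting material + protic impurity → quenched substrate (k = 0.490 M⁻¹ h⁻¹)
    intermediate A ⇌ intermediate B (K = 2.20, k = 0.0120 h⁻¹)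
    reagent + intermediate A ⇌ intermediate C (K = 0.820 M⁻¹, k = 0.650 M⁻¹ h⁻¹)
    target ⇌ isomer of the product (K = 1.40, k = 0.160 h⁻¹)
    intermediate A → target (k = 0.510 h⁻¹)

**Pair equilibrium.** In this flask the relaxation half-life of target and isomer, both ways together, is 2.53 h, short against 50 h. The pair is under thermodynamic control by then, at 0.715, where I had committed to a standing ratio of 0.622. The neighbour flask, like this one but charged with 0.600 equiv of reagent, ends at 0.715, with 12.6% target and 17.6% isomer.

The earlier runs and the new flask stem from a simulated flask with constants of no real substance; scatter was added.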